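**Strategy.** The oxocane (ring B: O, C7–C13) is cut at C10–C11 and O–C13, leaving a 2-bromo-pyranosyl acetate (ring A: O, C6–C10) that carries a racemic α-ethylallylsilane on the C7 oxygen. The key step exploits the 1,4-cis relation of that oxygen and C10 across ring A: in one flask the C7 oxygen first anchors the delivery of C11 to the C10 oxocarbenium ion (tethered Hosomi–Sakurai), then opens the bromonium ion of the new (E)-C12=C13 alkene at C13 (8-endo), which installs the C12 bromide anti to it. Ring A comes from an Achmatowicz rearrangement; the enyne is added last.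

Key step: step 9

Remark: carbons are numbered C1 (alkyne CH) to C15 (ethyl CH3) along the chain of the target; ring A is the tetrahydropyran, ring B the oxocane. The stereocenter of the racemic silane is destroyed in step 9.

Step 1
Reactants: 1 3-(furan-2-yl)-3-oxopropanenitrile
Product: 2 (3R)-3-(furan-2-yl)-3-hydroxypropanenitrile
Conditions: RuCl[(R,R)-TsDPEN](p-cymene) (1 mol%), HCO2H/Et3N (5:2), 25 °C
Reagents that add atoms: none
Why: Asymmetric transfer hydrogenation of the furyl ketone, in which the (R,R)-diamine ligand should direct hydride to the face that gives the (R)-carbinol (C6), as for aryl ketones.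

Step 2
Reactants: 2 (3R)-3-(furan-2-yl)-3-hydroxypropanenitrile
Product: 3 2-[(2R)-6-hydroxy-3-oxo-3,6-dihydro-2H-pyran-2-yl]acetonitrile (both anomers)
Conditions: NBS, NaHCO3, NaOAc, THF/H2O (4:1), 0 °C
Reagents that add atoms: water O
Why: Achmatowicz rearrangement, in which oxidation of the furan and ring expansion through the carbinol oxygen give the pyranone hemiacetal without touching C6.

Step 3
Reactants: 3 2-[(2R)-6-hydroxy-3-oxo-3,6-dihydro-2H-pyran-2-yl]acetonitrile
Product: 4 (2R,6R)-6-(cyanomethyl)-5-oxo-5,6-dihydro-2H-pyran-2-yl acetate (2,6-trans anomer)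
Conditions: Ac2O, pyridine, DMAP (cat.), CH2Cl2, −20 °C
Reagents that add atoms: acetic anhydride CC(=O)OC(C)=O
Why: Acylation of the hemiacetal, in which the 2,6-trans acetate (axial, favoured by the anomeric effect) should be the main anomer and is separated from the cis anomer by chromatography.

Step 4
Reactants: 4 (2R,6R)-6-(cyanomethyl)-5-oxo-5,6-dihydro-2H-pyran-2-yl acetate
Product: 6 (2R,3S,6R)-3-bromo-6-(cyanomethyl)-5-oxooxan-2-yl acetate (used crude), via silyl enol ether 5 (not isolated)
Conditions: Me3SiBr, CH2Cl2, −78 °C; then MeOH, −78 °C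
Reagents that add atoms: bromotrimethylsilane C[Si](C)(C)Br
Why: Conjugate (1,4) hydrobromination of the enone through its silyl enol ether, the bromide entering axially at C9 anti to the pseudo-axial anomeric acetate, which places Br cis to the C6 side chain.

Step 5
Reactants: 6 (2R,3S,6R)-3-bromo-6-(cyanomethyl)-5-oxooxan-2-yl acetate
Product: 7 (2R,3S,5R,6R)-3-bromo-6-(cyanomethyl)-5-hydroxyoxan-2-yl acetate
Conditions: LiBH(s-Bu)3 (L-Selectride), THF, −78 °C
Reagents that add atoms: none
Why: Ketone reduction with a bulky borohydride, which should attack equatorially (the axial path is blocked by the syn-axial C9 bromide) and give the axial C7 alcohol cis to the C6 side chain and to Br.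

Step 6
Reactants: 8 allyl(chloro)dimethylsilane
Product: 9 allyl(diisopropylamino)dimethylsilane
Conditions: LiN(i-Pr)2, THF, −78 → 25 °C
Reagents that add atoms: lithium diisopropylamide [Li+].CC(C)[N-]C(C)C
Why: Nucleophilic substitution at silicon (aminolysis of the chlorosilane by the lithium amide).

Step 7
Reactants: 9 allyl(diisopropylamino)dimethylsilane
Product: 11 (diisopropylamino)dimethyl(pent-1-en-3-yl)silane (racemic), via lithiated allylsilane 10 (not isolated)
Conditions: n-BuLi, TMEDA, Et2O, 0 °C; then EtI, −78 → 0 °C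
Reagents that add atoms: iodoethane CCI
Why: Deprotonation to the silyl-stabilised allyl anion and alkylation at the carbon next to silicon (α-alkylation of an aminosilyl allyl anion), the α over γ selectivity relying on the bulky amino group on silicon; the new stereocenter forms as a racemate.

Step 8
Reactants: 7 (2R,3S,5R,6R)-3-bromo-6-(cyanomethyl)-5-hydroxyoxan-2-yl acetate; 11 (diisopropylamino)dimethyl(pent-1-en-3-yl)silane
Product: 13 (2R,3S,5R,6R)-3-bromo-6-(cyanomethyl)-5-{[dimethyl(pent-1-en-3-yl)silyl]oxy}oxan-2-yl acetate (both epimers at the silicon-bearing carbon), via chlorosilane 12 (not isolated)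
Conditions: AcCl (1.0 equiv to 11), CH2Cl2, 0 °C; then 7, imidazole, DMAP (cat.), 25 °C
Reagents that add atoms: none
Why: Acetyl chloride cleaves the Si–N bond to the chlorosilane, which silylates the hindered axial C7 alcohol under imidazole catalysis (standard silyl ether formation).

Step 9
Reactants: 13 (2R,3S,5R,6R)-3-bromo-6-(cyanomethyl)-5-{[dimethyl(pent-1-en-3-yl)silyl]oxy}oxan-2-yl acetate
Product: 15 2-[(1R,3R,4S,6S,8R,10S)-4,10-dibromo-3-ethyl-2,7-dioxabicyclo[4.2.2]decan-8-yl]acetonitrile, via C-allyl silyl acetate 14 (not isolated)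
Conditions: Me3SiOTf (0.3 equiv), CH2Cl2 (0.005 M), −78 → −20 °C; then 2,4,4,6-tetrabromocyclohexa-2,5-dien-1-one, −78 → 0 °C
Reagents that add atoms: 2,4,4,6-tetrabromocyclohexa-2,5-dien-1-one O=C1C(Br)=CC(Br)(Br)C=C1Br
Why: Me3SiOTf ionises the anomeric acetate to the C10 oxocarbenium ion of ring A and the α-ethylallylsilane anchored on the C7 oxygen adds through its terminal carbon C11 (SE2′, hydrogen eclipsing the alkene) to give the (E)-C12=C13 alkene, the silyl cation taking up acetate (14); the bromine donor then forms the bromonium ion of this alkene and the same oxygen opens it at C13 with loss of silicon. The closest known reaction types are the temporary-silicon-tethered Hosomi–Sakurai allylation of acetal-derived oxocarbenium ions and the desilylative bromoetherification used for medium-ring bromo ethers. Ring B is closed by the C–O bond in an 8-endo anti opening of the bromonium ion, while the C–C bond is made inside a temporary silicon-containing ring that is lost in the second stage. C10 is set by the tether, which reaches only the face cis to the axial C7 oxygen (ring A as a boat, C9–Br pseudo-equatorial and unable to bridge); C12 and C13 are set relative to each other by anti addition to the (E)-alkene and relative to ring A by the bridged transition state, in which the ethyl group should avoid the bridge that carries the C9 bromide. The step needs cis delivery against the usual trans preference of 2-bromo oxocarbenium ions, secured by the tether and high dilution, and 8-endo rather than 7-exo opening, for which the lower electron density at C12 (closer to the bromo-acetal carbons) is relied on.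

Step 10
Reactants: 15 2-[(1R,3R,4S,6S,8R,10S)-4,10-dibromo-3-ethyl-2,7-dioxabicyclo[4.2.2]decan-8-yl]acetonitrile
Product: 16 2-[(1R,3R,4S,6S,8R,10S)-4,10-dibromo-3-ethyl-2,7-dioxabicyclo[4.2.2]decan-8-yl]acetaldehyde
Conditions: i-Bu2AlH, CH2Cl2, −78 °C; then aq. potassium sodium tartrate
Reagents that add atoms: water O
Why: Partial reduction of the nitrile to the aluminium imine, hydrolysed to the aldehyde on work-up (nitrile-to-aldehyde reduction), with the secondary bromides and ethers inert at −78 °C.

Step 11
Reactants: 16 2-[(1R,3R,4S,6S,8R,10S)-4,10-dibromo-3-ethyl-2,7-dioxabicyclo[4.2.2]decan-8-yl]acetaldehyde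
Product: 18 (1R,3R,4S,6S,8R,10S)-4,10-dibromo-3-ethyl-8-[(2E)-pent-2-en-4-yn-1-yl]-2,7-dioxabicyclo[4.2.2]decane (target), via trimethylsilyl enyne 17 (not isolated)
Conditions: (EtO)2P(O)CH2C≡CSiMe3, LiN(SiMe3)2, THF, −78 → 0 °C; then K2CO3, MeOH, 0 °C
Reagents that add atoms: diethyl [3-(trimethylsilyl)prop-2-yn-1-yl]phosphonate CCOP(=O)(CC#C[Si](C)(C)C)OCC
Why: Horner–Wadsworth–Emmons olefination with the lithiated propargylic phosphonate, which should give mainly the (E)-enyne, followed by methanolysis of the alkynyl silane.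

**Compound list**

1 | 3-(furan-2-yl)-3-oxopropanenitrile | N#CCC(=O)c1ccco1 | starting material
2 | (3R)-3-(furan-2-yl)-3-hydroxypropanenitrile | N#CC[C@@H](O)c1ccco1 | intermediate
3 | 2-[(2R)-6-hydroxy-3-oxo-3,6-dihydro-2H-pyran-2-yl]acetonitrile (both anomers) | N#CC[C@H]1OC(O)C=CC1=O | intermediate
4 | (2R,6R)-6-(cyanomethyl)-5-oxo-5,6-dihydro-2H-pyran-2-yl acetate | N#CC[C@H]1O[C@H](OC(C)=O)C=CC1=O | intermediate
5 | (2R,3S,6R)-3-bromo-6-(cyanomethyl)-5-[(trimethylsilyl)oxy]-3,6-dihydro-2H-pyran-2-yl acetate (not isolated) | N#CC[C@H]1O[C@H](OC(C)=O)[C@@H](Br)C=C1O[Si](C)(C)C | intermediate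
6 | (2R,3S,6R)-3-bromo-6-(cyanomethyl)-5-oxooxan-2-yl acetate | N#CC[C@H]1O[C@H](OC(C)=O)[C@@H](Br)CC1=O | intermediate
7 | (2R,3S,5R,6R)-3-bromo-6-(cyanomethyl)-5-hydroxyoxan-2-yl acetate | N#CC[C@H]1O[C@H](OC(C)=O)[C@@H](Br)C[C@H]1O | intermediate
8 | allyl(chloro)dimethylsilane | C=CC[Si](C)(C)Cl | starting material
9 | allyl(diisopropylamino)dimethylsilane | C=CC[Si](C)(C)N(C(C)C)C(C)C | intermediate
10 | lithium 1-[(diisopropylamino)dimethylsilyl]allyl anion (not isolated) | [Li+].C=C[CH-][Si](C)(C)N(C(C)C)C(C)C | intermediate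
11 | (diisopropylamino)dimethyl(pent-1-en-3-yl)silane (racemic) | C=CC(CC)[Si](C)(C)N(C(C)C)C(C)C | intermediate
12 | chloro(dimethyl)(pent-1-en-3-yl)silane (racemic, not isolated) | C=CC(CC)[Si](C)(C)Cl | intermediate
13 | (2R,3S,5R,6R)-3-bromo-6-(cyanomethyl)-5-{[dimethyl(pent-1-en-3-yl)silyl]oxy}oxan-2-yl acetate (both epimers at the silicon-bearing carbon) | N#CC[C@H]1O[C@H](OC(C)=O)[C@@H](Br)C[C@H]1O[Si](C)(C)C(CC)C=C | intermediate
14 | {[(2R,3R,5S,6S)-5-bromo-2-(cyanomethyl)-6-[(2E)-pent-2-en-1-yl]oxan-3-yl]oxy}(dimethyl)silyl acetate (not isolated) | N#CC[C@H]1O[C@@H](C/C=C/CC)[C@@H](Br)C[C@H]1O[Si](C)(C)OC(C)=O | intermediate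
15 | 2-[(1R,3R,4S,6S,8R,10S)-4,10-dibromo-3-ethyl-2,7-dioxabicyclo[4.2.2]decan-8-yl]acetonitrile | N#CC[C@H]1O[C@H]2C[C@H](Br)[C@@H](CC)O[C@@H]1C[C@@H]2Br | intermediate
16 | 2-[(1R,3R,4S,6S,8R,10S)-4,10-dibromo-3-ethyl-2,7-dioxabicyclo[4.2.2]decan-8-yl]acetaldehyde | O=CC[C@H]1O[C@H]2C[C@H](Br)[C@@H](CC)O[C@@H]1C[C@@H]2Br | intermediate
17 | {(3E)-5-[(1R,3R,4S,6S,8R,10S)-4,10-dibromo-3-ethyl-2,7-dioxabicyclo[4.2.2]decan-8-yl]pent-3-en-1-yn-1-yl}trimethylsilane (not isolated) | C[Si](C)(C)C#C/C=C/C[C@H]1O[C@H]2C[C@H](Br)[C@@H](CC)O[C@@H]1C[C@@H]2Br | intermediate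
18 | (1R,3R,4S,6S,8R,10S)-4,10-dibromo-3-ethyl-8-[(2E)-pent-2-en-4-yn-1-yl]-2,7-dioxabicyclo[4.2.2]decane | C#C/C=C/C[C@H]1O[C@H]2C[C@H](Br)[C@@H](CC)O[C@@H]1C[C@@H]2Br | target

**Step count.** 11 steps in total; the longest linear sequence is 9 steps (steps 1–5 and 8–11), with steps 6–7 as a two-step side branch.

**Steps most likely to fail**

Step 9. The tethered 1,4-delivery may lose to intermolecular allyl transfer or elimination, and the bromonium ion may be opened 7-exo or on the other alkene face. The fallback sets out from 7 and returns at 15. It joins the C7 oxygen to C13 first and closes the ring by C–C bond formation. Iridium-catalysed branched-selective allylic etherification of the zinc alkoxide of 7 with methyl (E)-pent-2-en-1-yl carbonate ([Ir(cod)Cl]2, chiral phosphoramidite ligand, Et2Zn, THF) should give the (3R)-pent-1-en-3-yl ether F1, with C13 set by the ligand. SnBr4 in CH2Cl2 at −78 °C then ionises the anomeric acetate; the terminal alkene attacks C10 in an 8-endo Prins cyclisation, possible only cis to the C7 oxygen, and bromide captures C12 to give 15.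

Step 4. The conjugate addition may reverse (loss of HBr) on work-up, the anomeric acetate may exchange, or facial control may be poor. The fallback sets out from 4 and returns at 7. SmI2 (THF, MeOH, −78 °C) removes the allylic anomeric acetate reductively and the dienolate is protonated at C8 to give the enol ether ketone F2. LiBH(s-Bu)3 reduces it to the cis glycal alcohol F3. NBS in acetic acid then adds bromine and acetate trans-diaxially across C9=C10, as for galactal-type glycals, to give 7.

Step 11. The olefination may give incomplete (E)-selectivity, and the base may cause β-elimination of the ring oxygen from the β-alkoxy aldehyde. The fallback sets out from 16 and returns at 17. Takai olefination (CrCl2, CHI3, THF, 0 °C) should give the (E)-vinyl iodide F4 under non-basic conditions. Sonogashira coupling with trimethylsilylacetylene (Pd(PPh3)4, CuI, i-Pr2NH) gives 17, which is desilylated as in step 11.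

**Further compounds**

F1 | step 9 | (2R,3S,5R,6R)-3-bromo-6-(cyanomethyl)-5-{[(3R)-pent-1-en-3-yl]oxy}oxan-2-yl acetate | N#CC[C@H]1O[C@H](OC(C)=O)[C@@H](Br)C[C@H]1O[C@H](CC)C=C
F2 | step 4 | 2-[(2R)-3-oxo-3,4-dihydro-2H-pyran-2-yl]acetonitrile | N#CC[C@H]1OC=CCC1=O
F3 | step 4 | 2-[(2R,3R)-3-hydroxy-3,4-dihydro-2H-pyran-2-yl]acetonitrile | N#CC[C@H]1OC=CC[C@H]1O
F4 | step 11 | (1R,3R,4S,6S,8R,10S)-4,10-dibromo-3-ethyl-8-[(2E)-3-iodoprop-2-en-1-yl]-2,7-dioxabicyclo[4.2.2]decane | I/C=C/C[C@H]1O[C@H]2C[C@H](Br)[C@@H](CC)O[C@@H]1C[C@@H]2Br
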